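**Retrosynthetic overview**
1. Target ⇒ cut the aryl C6–CH2 bond: a 6-iodo-8-propionylchromene-5,7-diol plus a boron homoenolate of propionylfilicinic acid (CH2–BF3K on the triketone). In this Suzuki–Miyaura union the bridging carbon is the nucleophile and the phloroglucinol carbon the electrophile, so only the cross-dimer can form.
2. Homoenolate ⇒ propionylfilicinic acid + BrCH2Bpin (C-alkylation, then KHF2); the dearomatised triketone ring ⇒ gem-dimethylation of flopropione.
3. Aryl iodide ⇒ chromene + N-iodosuccinimide; pyran ring ⇒ 4-O-silyl flopropione + prenal (oxa-6π), the silyl ether forcing closure onto the hydroxyl ortho to the ketone.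
4. Ring order: triketone ring (step 1) and pyran ring (step 4) on separate branches; union last (step 6); no ring is formed after it.

Assumption: the SMILES has no stereocentre and no stereogenic double bond (the chromene alkene is endocyclic), so the target is achiral and is made as the single compound, in the tautomer drawn.

**Route**

Step 1
Reactants: 1 flopropione (1-(2,4,6-trihydroxyphenyl)propan-1-one)
Product: 2 propionylfilicinic acid (3,5-dihydroxy-4,4-dimethyl-2-propanoylcyclohexa-2,5-dien-1-one)
Conditions: NaOMe (3.5 equiv), MeI (2.2 equiv), MeOH, 0 to 23 °C; then 1 M HCl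
Reagents that add atoms: iodomethane, CI
Why: Dearomative double C-methylation of the phloroglucinol enolate (enolate alkylation), the second methyl entering the same ring carbon to give the cross-conjugated triketone as is known for acylphloroglucinols; no stereocentre is formed.

Step 2
Reactants: 2 propionylfilicinic acid; 3 2-(bromomethyl)-4,4,5,5-tetramethyl-1,3,2-dioxaborolane (BrCH2Bpin)
Product: 5 potassium trifluoro[(2,4-dihydroxy-3,3-dimethyl-6-oxo-5-propanoylcyclohexa-1,4-dien-1-yl)methyl]borate, via pinacol boronate 4 (not isolated)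
Conditions: K2CO3 (1.1 equiv), NaI (10 mol %), acetone, 23 °C; then KHF2 (3 equiv), MeOH/H2O, 0 to 23 °C
Reagents that add atoms: potassium hydrogen difluoride, [K+].F[H-]F
Why: Finkelstein-assisted SN2 C-alkylation of the soft triketone enolate at its only free ring CH by the α-boryl halide (activated by the vacant boron orbital, as in malonate alkylations with halomethylboronates), then standard KHF2 exchange, gives a bench-stable β-boryl ketone, that is, a boron homoenolate.

Step 3
Reactants: 1 flopropione
Product: 6 1-[4-(tert-butyldimethylsilyloxy)-2,6-dihydroxyphenyl]propan-1-one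
Conditions: TBSCl (1.05 equiv), imidazole (2.2 equiv), DMF, 0 °C
Reagents that add atoms: tert-butyldimethylsilyl chloride, CC(C)(C)[Si](C)(C)Cl
Why: Selective silyl ether formation at the para hydroxyl, which is the most acidic, the least hindered and the only one not flanking (hydrogen-bonded to) the ketone.

Step 4
Reactants: 6 1-[4-(tert-butyldimethylsilyloxy)-2,6-dihydroxyphenyl]propan-1-one; 7 3-methylbut-2-enal (prenal)
Product: 9 1-(5,7-dihydroxy-2,2-dimethyl-2H-chromen-8-yl)propan-1-one, via silyl chromene 8 (not isolated)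
Conditions: ethylenediammonium diacetate (10 mol %), toluene, 110 °C; then KHF2 (2 equiv), MeOH, 23 °C
Reagents that add atoms: none
Why: Knoevenagel-type condensation and oxa-6π electrocyclisation (2H-chromene annulation) can only close onto a hydroxyl ortho to the ketone because O-4 is blocked, which fixes the 8-acyl pattern as in alloevodionol-type syntheses, and KHF2 in methanol then cleaves the phenolic silyl ether selectively.

Step 5
Reactants: 9 1-(5,7-dihydroxy-2,2-dimethyl-2H-chromen-8-yl)propan-1-one
Product: 10 1-(5,7-dihydroxy-6-iodo-2,2-dimethyl-2H-chromen-8-yl)propan-1-one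
Conditions: N-iodosuccinimide (1.0 equiv), MeCN, 0 °C, dark
Reagents that add atoms: N-iodosuccinimide, O=C1CCC(=O)N1I
Why: Electrophilic aromatic iodination at the single free ring position, which lies between two hydroxyls and para to the ring oxygen and is therefore far more reactive than the chromene alkene.

Step 6
Reactants: 10 1-(5,7-dihydroxy-6-iodo-2,2-dimethyl-2H-chromen-8-yl)propan-1-one; 5 potassium trifluoro[(2,4-dihydroxy-3,3-dimethyl-6-oxo-5-propanoylcyclohexa-1,4-dien-1-yl)methyl]borate (1.3 equiv)
Product: 11 6-[(5,7-dihydroxy-2,2-dimethyl-8-propanoyl-2H-chromen-6-yl)methyl]-3,5-dihydroxy-4,4-dimethyl-2-propanoylcyclohexa-2,5-dien-1-one (target)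
Conditions: Pd(OAc)2 (5 mol %), 2-dicyclohexylphosphino-2',6'-diisopropoxybiphenyl (RuPhos, 10 mol %), K2CO3 (4 equiv), 1,4-dioxane/H2O (4:1), degassed, 85 °C; then 1 M HCl to pH 3
Reagents that add atoms: none
Why: Proposed new method: a Suzuki–Miyaura sp2–sp3 coupling in which the bridging carbon (an electrophile in the usual formaldehyde or methylene-trione union) reacts as a nucleophilic boron homoenolate with the phloroglucinol carbon made electrophilic as its iodide, through oxidative addition of the carbon–iodine bond to zerovalent palladium, base-promoted transmetalation of the allyl/benzyl-like CH2–B bond of the hydrolysed trifluoroborate and reductive elimination from an alkylpalladium that has no β-hydrogen (the adjacent ring carbon is a fully substituted enolate carbon); the closest known reactions are couplings of potassium β-trifluoroborato ketones, esters and amides and of benzyltrifluoroborates with aryl halides, and Suzuki couplings of unprotected halophenols.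

**Compound list**
1 | flopropione, 1-(2,4,6-trihydroxyphenyl)propan-1-one | CCC(=O)c1c(O)cc(O)cc1O | starting material
2 | propionylfilicinic acid, 3,5-dihydroxy-4,4-dimethyl-2-propanoylcyclohexa-2,5-dien-1-one | CCC(=O)C1=C(O)C(C)(C)C(O)=CC1=O | intermediate
3 | 2-(bromomethyl)-4,4,5,5-tetramethyl-1,3,2-dioxaborolane | CC1(C)OB(CBr)OC1(C)C | starting material
4 | 3,5-dihydroxy-4,4-dimethyl-2-propanoyl-6-[(4,4,5,5-tetramethyl-1,3,2-dioxaborolan-2-yl)methyl]cyclohexa-2,5-dien-1-one (pinacol boronate) | CCC(=O)C1=C(O)C(C)(C)C(O)=C(CB2OC(C)(C)C(C)(C)O2)C1=O | intermediate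
5 | potassium trifluoro[(2,4-dihydroxy-3,3-dimethyl-6-oxo-5-propanoylcyclohexa-1,4-dien-1-yl)methyl]borate | [K+].F[B-](F)(F)CC1=C(O)C(C)(C)C(O)=C(C(=O)CC)C1=O | intermediate
6 | 1-[4-(tert-butyldimethylsilyloxy)-2,6-dihydroxyphenyl]propan-1-one | CCC(=O)c1c(O)cc(O[Si](C)(C)C(C)(C)C)cc1O | intermediate
7 | 3-methylbut-2-enal (prenal) | CC(C)=CC=O | starting material
8 | 1-[5-(tert-butyldimethylsilyloxy)-7-hydroxy-2,2-dimethyl-2H-chromen-8-yl]propan-1-one (silyl chromene) | CCC(=O)c1c(O)cc(O[Si](C)(C)C(C)(C)C)c2C=CC(C)(C)Oc12 | intermediate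
9 | 1-(5,7-dihydroxy-2,2-dimethyl-2H-chromen-8-yl)propan-1-one | CCC(=O)c1c(O)cc(O)c2C=CC(C)(C)Oc12 | intermediate
10 | 1-(5,7-dihydroxy-6-iodo-2,2-dimethyl-2H-chromen-8-yl)propan-1-one | CCC(=O)c1c(O)c(I)c(O)c2C=CC(C)(C)Oc12 | intermediate
11 | 6-[(5,7-dihydroxy-2,2-dimethyl-8-propanoyl-2H-chromen-6-yl)methyl]-3,5-dihydroxy-4,4-dimethyl-2-propanoylcyclohexa-2,5-dien-1-one | CCC(=O)C1=C(O)C(C)(C)C(O)=C(Cc2c(O)c3c(c(C(=O)CC)c2O)OC(C)(C)C=C3)C1=O | target

**Totals**
Total steps: 6 (convergent). Longest linear sequence: 4 steps (steps 3, 4, 5, 6).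

**Steps most likely to fail, with fallbacks**

Step 6 (the unprotected homoenolate coupling; hydrodeiodination of the electron-rich bis-phenoxide or protodeboronation of the trifluoroborate may compete). The fallback sets out from 10: both phenols are masked with chloromethyl methyl ether and NaH (DMF, 0 °C) to give 1-[6-iodo-5,7-bis(methoxymethoxy)-2,2-dimethyl-2H-chromen-8-yl]propan-1-one F1. This neutral aryl iodide is coupled with 5 (Pd(OAc)2, RuPhos, K2CO3, toluene/H2O, 85 °C) to give 6-{[5,7-bis(methoxymethoxy)-2,2-dimethyl-8-propanoyl-2H-chromen-6-yl]methyl}-3,5-dihydroxy-4,4-dimethyl-2-propanoylcyclohexa-2,5-dien-1-one F2. The acetals are then cleaved with HCl in MeOH at 40 °C, which comes back to the route at 11.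

Step 2 (O-alkylation of the triketone enolate or a sluggish substitution). The fallback sets out from 2: a Mannich reaction with dimethylmethylideneammonium iodide (MeCN, 23 °C) gives 6-[(dimethylamino)methyl]-3,5-dihydroxy-4,4-dimethyl-2-propanoylcyclohexa-2,5-dien-1-one F3. Warming F3 with bis(pinacolato)diboron, CuCl (10 mol %), 4,5-bis(diphenylphosphino)-9,9-dimethylxanthene and KOtBu in THF/MeOH at 50 °C releases the exocyclic methylene trione in the flask, and the boryl–copper species adds to it in conjugate fashion. This comes back to the route at 4, which is converted to 5 with KHF2 as before.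

Step 4 (loss of the silyl ether on heating, or poor annulation next to the bulky silyloxy group). The fallback sets out from 6: C-prenylation with prenyl bromide and DBU (THF, 0 °C) gives 1-[4-(tert-butyldimethylsilyloxy)-2,6-dihydroxy-3-(3-methylbut-2-en-1-yl)phenyl]propan-1-one F4. Dehydrogenative cyclisation with 2,3-dichloro-5,6-dicyano-1,4-benzoquinone (benzene, 80 °C) then closes the pyran onto the only free ortho hydroxyl and comes back to the route at 8, which is desilylated as in step 4.

**Further compounds**
F1 | step 6 | 1-[6-iodo-5,7-bis(methoxymethoxy)-2,2-dimethyl-2H-chromen-8-yl]propan-1-one | CCC(=O)c1c(OCOC)c(I)c(OCOC)c2C=CC(C)(C)Oc12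
F2 | step 6 | 6-{[5,7-bis(methoxymethoxy)-2,2-dimethyl-8-propanoyl-2H-chromen-6-yl]methyl}-3,5-dihydroxy-4,4-dimethyl-2-propanoylcyclohexa-2,5-dien-1-one | CCC(=O)C1=C(O)C(C)(C)C(O)=C(Cc2c(OCOC)c3c(c(C(=O)CC)c2OCOC)OC(C)(C)C=C3)C1=O
F3 | step 2 | 6-[(dimethylamino)methyl]-3,5-dihydroxy-4,4-dimethyl-2-propanoylcyclohexa-2,5-dien-1-one | CCC(=O)C1=C(O)C(C)(C)C(O)=C(CN(C)C)C1=O
F4 | step 4 | 1-[4-(tert-butyldimethylsilyloxy)-2,6-dihydroxy-3-(3-methylbut-2-en-1-yl)phenyl]propan-1-one | CCC(=O)c1c(O)cc(O[Si](C)(C)C(C)(C)C)c(CC=C(C)C)c1O
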